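**Plan**
1. The eight-membered ring C2–C3–C4–C7–C9–C18–C19–C20 holds the C7 ketone and the C19=C20 enol four atoms apart (a cyclooct-4-enone), so C2–C3 is cut and C7–C19 re-joined to give a cis-1,2-dialkenylcyclobutanol on the cage.
2. Further cuts: C4–CH3 and the O6/O21 oxygens (late), C18–C9 and C19–C7 (cyclobutane, [2+2]), C19–C20 and C10–C9 (side arms), O17–C15 (ether bridge), C18–C19 (Dieckmann), C25–C12 and C26–C27 (Diels–Alder).
3. Forward: cyclohexene → spiro tetronic acid → 2-oxabicyclo[2.2.2]octane fused to a butenolide → cyclopentane and cyclobutane in one photochemical step → eight-membered ring by oxy-Cope → α-ketol and enolised β-keto lactone.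
4. Absolute configuration comes from the (S)-4-benzyloxazolidinone auxiliary in the Diels–Alder step (C12, C27); these relay to C25 (enolate hydroxylation) and C13/C15 (directed epoxidation, inversion at C15 on bridging).
5. C10 is set by a reagent-controlled ynone reduction, C9/C18/C19 by the tether in the [2+2], C2 by the (Z)-propenyl geometry in the boat, C4 by methyl addition to the outer face of a 1,2-dione.
6. Atom numbers (C1–C28, O6–O24) are the positions of the atoms in the target SMILES string.

Key step: step 27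

Assumption: reagents reach C4 of the tub-shaped cycloocta-1,5-diene only from its outer face, where an oxidant acting on a C4-methyl enol ether would place the hydroxyl on the wrong side; C7 therefore carries vinyl, and the C4 methyl is added last as the nucleophile.

**Route**

Step 1
Reactants: 1 (E)-2-methylbut-2-enal; 2 triethyl phosphonoacetate
Product: 3 ethyl (2E,4E)-4-methylhexa-2,4-dienoate
Conditions: NaH, THF, 0 °C → rt
Reagents that add atoms: none
Why: Horner–Wadsworth–Emmons olefination with a stabilised phosphonate should form C12=C13 E-selectively and leave the E-configured C15=C27 bond untouched.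

Step 2
Reactants: 3 ethyl (2E,4E)-4-methylhexa-2,4-dienoate
Product: 4 (2E,4E)-4-methylhexa-2,4-dien-1-ol
Conditions: (i-Bu)2AlH, CH2Cl2, −78 °C
Reagents that add atoms: none
Why: Hydride reduction of a conjugated ester with (i-Bu)2AlH proceeds 1,2 and should give the dienol without touching the diene.

Step 3
Reactants: 4 (2E,4E)-4-methylhexa-2,4-dien-1-ol
Product: 5 (2E,4E)-4-methylhexa-2,4-dien-1-yl 4-methoxybenzyl ether
Conditions: NaH, PMBCl, Bu4NI (cat.), THF, 0 °C → rt
Reagents that add atoms: 4-methoxybenzyl chloride, COc1ccc(CCl)cc1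
Why: Williamson etherification of the primary alkoxide masks C10–OH with a group that survives Lewis acid, strong base and mild acid and is later removed oxidatively.

Step 4
Reactants: 6 (S)-4-benzyloxazolidin-2-one; 7 acryloyl chloride
Product: 8 (S)-3-acryloyl-4-benzyloxazolidin-2-one
Conditions: n-BuLi, THF, −78 °C; then 7, −78 → 0 °C
Reagents that add atoms: none
Why: N-acylation of the lithiated oxazolidinone with the acid chloride is the standard entry to the chiral acrylimide.

Step 5
Reactants: 5 dienyl PMB ether; 8 (S)-3-acryloyl-4-benzyloxazolidin-2-one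
Product: 9 Diels–Alder adduct, (S)-4-benzyl-3-acyloxazolidin-2-one whose acyl group is the all-cis 2-(PMB-oxymethyl)-4,5-dimethylcyclohex-3-ene-1-carbonyl unit (C25, C12, C27 substituents cis)
Conditions: Et2AlCl (1.4 equiv), CH2Cl2, −78 °C
Reagents that add atoms: none
Why: In this Lewis-acid-promoted Diels–Alder reaction the chelated s-cis acrylimide should be attacked endo on the Cα face away from the benzyl group, which sets C12 and C27 cis to each other and to the acyl group from the (E,E)-diene, with C27, the terminus next to the C15 methyl and remote from the C12 substituent, bonding to the β-carbon C26.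

Step 6
Reactants: 9 Diels–Alder adduct
Product: 10 benzyl (all-cis) 2-(PMB-oxymethyl)-4,5-dimethylcyclohex-3-ene-1-carboxylate
Conditions: BnOH, n-BuLi, THF, −78 → 0 °C
Reagents that add atoms: benzyl alcohol, OCc1ccccc1
Why: Transesterification with lithium benzyloxide attacks the exocyclic imide carbonyl and releases the auxiliary; the C25 centre is made planar in the next step, so its integrity is not critical.

Step 7
Reactants: 10 benzyl ester
Product: 11 benzyl 1-hydroxy ester (C25–OH trans to the C12 side chain, ester cis to it)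
Conditions: KN(SiMe3)2, THF, −78 °C; then 2-(phenylsulfonyl)-3-phenyloxaziridine
Reagents that add atoms: 2-(phenylsulfonyl)-3-phenyloxaziridine, O=S(=O)(c1ccccc1)N1OC1c1ccccc1
Why: In this enolate hydroxylation with an N-sulfonyloxaziridine, allylic 1,3-strain turns the C12 side chain perpendicular to the exocyclic enolate, so the oxidant should enter anti to it and to the C27 methyl, placing O24 trans to C10.

Step 8
Reactants: 11 hydroxy ester
Product: 12 epoxy alcohol (C13–C15 epoxide cis to C25–OH)
Conditions: VO(acac)2 (cat.), t-BuOOH, CH2Cl2, 0 °C → rt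
Reagents that add atoms: tert-butyl hydroperoxide, CC(C)(C)OO
Why: In this hydroxyl-directed vanadium-catalysed epoxidation the homoallylic tertiary C25–OH delivers the peroxide to its own face of C13=C15, which is also the face remote from the C12 and C27 substituents.

Step 9
Reactants: 12 epoxy alcohol
Product: 13 C25 acetate of 12
Conditions: Ac2O, DMAP, Et3N, CH2Cl2, rt
Reagents that add atoms: acetic anhydride, CC(=O)OC(C)=O
Why: DMAP-catalysed acylation of the tertiary α-hydroxy ester installs the two carbons C19 and C22 under conditions that leave the epoxide intact.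

Step 10
Reactants: 13 acetoxy ester
Product: 15 bridged tetronate alcohol (2-oxabicyclo[2.2.2]octane with the C15–O17–C18 bridge, fused to the butenolide at C18–C25; C13–OH anti to the bridge), via spiro tetronic acid 14 (not isolated)
Conditions: LiN(SiMe3)2, THF, −78 → 0 °C; aq. HCl; then CSA (cat.), CH2Cl2, rt
Reagents that add atoms: none
Why: Dieckmann condensation of the acetate enolate onto the geminal benzyl ester gives the spiro tetronic acid, whose enol oxygen, the only nucleophile the rigid butenolide points toward C15, should then open the protonated epoxide at the tertiary carbon with inversion (acid-catalysed epoxide-opening etherification of the cineole type), leaving C13–OH trans to O17.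

Step 11
Reactants: 15 bridged tetronate alcohol
Product: 16 C13 tert-butyldimethylsilyl ether of 15
Conditions: TBSOTf, 2,6-lutidine, CH2Cl2, −78 → 0 °C
Reagents that add atoms: tert-butyldimethylsilyl triflate, CC(C)(C)[Si](C)(C)OS(=O)(=O)C(F)(F)F
Why: Silylation with the silyl triflate is needed for the hindered secondary alcohol next to the quaternary C15.

Step 12
Reactants: 16 silyl ether
Product: 17 C19-(benzyloxymethyl) tetronate
Conditions: LiN(i-Pr)2, THF, −78 °C; then BnOCH2Cl, −78 → −20 °C
Reagents that add atoms: benzyl chloromethyl ether, ClCOCc1ccccc1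
Why: Vinylic deprotonation at C3 of a 4-alkoxy-5,5-disubstituted butenolide, the only acidic site since C25 is quaternary, and alkylation of the vinyllithium install C20 at an sp3 oxidation level that does not disturb the later photochemistry.

Step 13
Reactants: 17 benzyloxymethyl tetronate
Product: 18 primary alcohol (C10–OH)
Conditions: DDQ, CH2Cl2/pH 7 buffer, 0 °C
Reagents that add atoms: none
Why: Oxidative cleavage of the 4-methoxybenzyl ether is much faster than attack on the benzyl ether, the silyl ether or the electron-poor tetronate.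

Step 14
Reactants: 18 primary alcohol
Product: 19 C10 aldehyde
Conditions: Dess–Martin periodinane, NaHCO3, CH2Cl2, 0 °C → rt
Reagents that add atoms: none
Why: Dess–Martin oxidation is near-neutral and should not epimerise the α-centre C12.

Step 15
Reactants: 19 aldehyde; 20 ethynylmagnesium bromide
Product: 21 propargylic alcohols (both C10 epimers)
Conditions: THF, −78 °C
Reagents that add atoms: none
Why: Grignard 1,2-addition to the aldehyde brings in C9 and C7; the C10 configuration is corrected in the next two steps.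

Step 16
Reactants: 21 propargylic alcohols
Product: 22 ynone (C10 ketone)
Conditions: Dess–Martin periodinane, NaHCO3, CH2Cl2, 0 °C
Reagents that add atoms: none
Why: Dess–Martin oxidation converges both epimers on one ynone without base that could add to the terminal alkyne.

Step 17
Reactants: 22 ynone
Product: 23 (S)-propargylic alcohol at C10
Conditions: (S)-Me-CBS, BH3·SMe2, THF, −30 °C
Reagents that add atoms: none
Why: In this Corey–Bakshi–Shibata reduction the ethynyl group acts as the small and the branched ring carbon C12 as the large ketone substituent, so the (S)-catalyst should give the (S)-carbinol that corresponds to C10 of the target.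

Step 18
Reactants: 23 propargylic alcohol
Product: 24 C10, C13 bis(tert-butyldimethylsilyl) ether with terminal alkyne
Conditions: TBSOTf, 2,6-lutidine, CH2Cl2, −78 °C
Reagents that add atoms: tert-butyldimethylsilyl triflate, CC(C)(C)[Si](C)(C)OS(=O)(=O)C(F)(F)F
Why: Silyl ether formation protects O11 for the oxidation and organometallic steps that follow.

Step 19
Reactants: 24 alkyne
Product: 25 (E)-alkenyl pinacol boronate (C9=C7–Bpin)
Conditions: pinacolborane, Cp2Zr(H)Cl (cat.), CH2Cl2, rt
Reagents that add atoms: pinacolborane, CC1(C)OBOC1(C)C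
Why: Zirconium-catalysed syn-hydroboration of the terminal alkyne is anti-Markovnikov and places boron on C7 as a latent hydroxyl that can be unmasked without base.

Step 20
Reactants: 25 alkenyl boronate
Product: 26 photocycloadduct, cage-fused cyclobutane (C18–C9 and C19–C7 formed; C7–Bpin as both epimers; C19 CH2OBn)
Conditions: hν (254 nm), t-BuOH, rt
Reagents that add atoms: none
Why: In this intramolecular enone–alkene [2+2] photocycloaddition of a tetronate the three-atom tether C25–C12–C10 should lead to C18–C9 closure to the cyclopentane and then C19–C7 closure (straight adduct), and because the alkene can reach only the tetronate face on the C12 side, C9, C18 and C19 are set by the cage while C7 is oxidised later.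

Step 21
Reactants: 26 photocycloadduct
Product: 27 C20 primary alcohol
Conditions: H2, Pd(OH)2/C, EtOAc, rt
Reagents that add atoms: none
Why: Hydrogenolysis of the benzyl ether is safe here because no alkene is present and the boronate and silyl ethers are inert.

Step 22
Reactants: 27 alcohol
Product: 28 C20 aldehyde
Conditions: Dess–Martin periodinane, NaHCO3, CH2Cl2, rt
Reagents that add atoms: none
Why: Dess–Martin oxidation of the neopentyl alcohol gives an aldehyde on a quaternary carbon that cannot enolise.

Step 23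
Reactants: 28 aldehyde; 29 ethyltriphenylphosphonium bromide
Product: 30 C19 (Z)-prop-1-enyl cyclobutyl boronate
Conditions: 29, KN(SiMe3)2, THF, 0 °C; then 28, −78 → 0 °C
Reagents that add atoms: none
Why: Wittig olefination with a non-stabilised ylide under salt-free conditions should give the (Z)-alkene, a preference that hindered α-quaternary aldehydes reinforce.

Step 24
Reactants: 30 boronate
Product: 31 cyclobutanol (C7–OH, both epimers)
Conditions: NaBO3·4H2O, THF/pH 7 buffer, 0 °C
Reagents that add atoms: sodium perborate tetrahydrate, [Na+].[O-]B=O.OO.O.O.O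
Why: Oxidation of the C–B bond with perborate is close to neutral, which avoids the alkoxide that could open the β-hydroxy lactone cyclobutane by retro-aldol cleavage.

Step 25
Reactants: 31 cyclobutanol
Product: 32 cyclobutanone (C7=O)
Conditions: Dess–Martin periodinane, NaHCO3, CH2Cl2, 0 °C
Reagents that add atoms: none
Why: Dess–Martin oxidation converges both C7 epimers on the ketone, whose α-carbon C19 is quaternary and whose other α-carbon C9 is held by the ring fusion.

Step 26
Reactants: 32 cyclobutanone; 33 vinylmagnesium bromide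
Product: 34 cis-1,2-dialkenylcyclobutanol (vinyl and OH on C7, (Z)-propenyl on C19, the two alkenyl groups cis)
Conditions: THF, −78 °C; AcOH quench at −78 °C
Reagents that add atoms: none
Why: Grignard 1,2-addition to the strained ketone should occur from the convex face of the cyclobutane, opposite the fused lactone and cyclopentane, which puts vinyl cis to the propenyl group, and the cold quench avoids premature reaction of the magnesium alkoxide.

Step 27
Reactants: 34 cis-1,2-dialkenylcyclobutanol
Product: 36 eight-membered trimethylsilyl enol ether (C4=C7–OSiMe3; C19=C20 alkylidene lactone; C2 methyl stereocentre), via potassium enolate 35 (not isolated)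
Conditions: KN(SiMe3)2, 18-crown-6, THF, −78 → −20 °C; then Me3SiCl, Et3N, −78 °C
Reagents that add atoms: chlorotrimethylsilane, C[Si](C)(C)Cl
Why: The potassium alkoxide of 34 has its vinyl (C7) and (Z)-propenyl (C19) groups cis on the convex face of the cyclobutane and should undergo a charge-accelerated [3,3]-sigmatropic shift, the anionic oxy-Cope rearrangement of a cis-1,2-dialkenylcyclobutanol to a cyclooct-4-enone enolate, in which C2–C3 forms as C7–C19 breaks and the four-membered-ring strain is released. The eight-membered ring closes through the C2–C3 bond within a six-atom boat array, the only geometry a cis-dialkenylcyclobutane allows, so both new ring alkenes (C4=C7 enolate and C19=C20) are cis. The one new stereocentre, C2, is set by the (Z)-geometry of the propenyl group, whose methyl points inward over the ring in the boat, together with the fixed convex-face attachment at C19. The step needs the [3,3] course and not retro-aldol fragmentation toward the lactone dienolate followed by 1,3-recombination at C19; the cis arrangement keeps C2 and C3 within bonding distance, and a lactone-stabilised dienyl anion formed stepwise should not rotate about C20–C2 below −20 °C, so the same product is expected either way. Me3SiCl/Et3N then silylates the C7 enolate on oxygen.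

Step 28
Reactants: 36 silyl enol ether
Product: 37 α-hydroxy ketone (C4–OH, C7=O)
Conditions: dimethyldioxirane, acetone/CH2Cl2, −40 °C; aq. citric acid, THF
Reagents that add atoms: dimethyldioxirane, CC1(C)OO1
Why: Rubottom oxidation epoxidises the electron-rich enol ether in preference to the electron-poor alkylidene lactone; the C4 configuration formed here is erased at the dione stage.

Step 29
Reactants: 37 α-hydroxy ketone
Product: 39 diol (C4–OH, C20–OH; C19–H), via C20 pinacol boronate 38 (not isolated)
Conditions: B2pin2, CuCl (cat.), Xantphos (cat.), NaOt-Bu (cat.), MeOH, THF, rt; then NaBO3·4H2O, THF/H2O, 0 °C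
Reagents that add atoms: bis(pinacolato)diboron, CC1(C)OB(OC1(C)C)B1OC(C)(C)C(C)(C)O1; sodium perborate tetrahydrate, [Na+].[O-]B=O.OO.O.O.O
Why: Copper-catalysed conjugate borylation of the s-cis-locked alkylidene lactone followed by C–B oxidation places oxygen on C20; the C19 and C20 configurations are lost on oxidation to the enol.

Step 30
Reactants: 39 diol
Product: 40 C4,C7-dione with enolised β-keto lactone (C20–OH enol)
Conditions: Dess–Martin periodinane (excess), NaHCO3, CH2Cl2, rt
Reagents that add atoms: none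
Why: Dess–Martin oxidation converts the acyloin into the 1,2-dione and the β-hydroxy lactone into the β-keto lactone, which should rest as the C19=C20 enol conjugated with the lactone carbonyl so that C2 is not epimerised.

Step 31
Reactants: 40 dione; 41 methylmagnesium bromide
Product: 42 bis(tert-butyldimethylsilyl) ether of the target (C4 tertiary alcohol)
Conditions: 41 (3 equiv), THF, −78 °C
Reagents that add atoms: none
Why: In this Grignard addition the first equivalent deprotonates the enol to an inert magnesium enolate and the next should add to C4, the dione carbonyl flanked by CH2 and not by the ring-fusion carbon C9, from the outer face of the ring, which places the methyl on the same side as the C2 methyl and the hydroxyl inward as in the target.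

Step 32
Reactants: 42 bis-silyl ether
Product: 43 target, CNP0115071.1
Conditions: HF·pyridine, pyridine/THF, 0 °C → rt
Reagents that add atoms: none
Why: Fluoride-mediated desilylation under mildly acidic conditions frees O11 and O14 without the base that could trigger α-ketol rearrangement or epimerise C2.

**Compound list**
1 | (E)-2-methylbut-2-enal | C/C=C(\C)C=O | starting material
2 | triethyl phosphonoacetate | CCOC(=O)CP(=O)(OCC)OCC | starting material
3 | ethyl (2E,4E)-4-methylhexa-2,4-dienoate | C/C=C(C)/C=C/C(=O)OCC | intermediate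
4 | (2E,4E)-4-methylhexa-2,4-dien-1-ol | C/C=C(C)/C=C/CO | intermediate
5 | (2E,4E)-4-methylhexa-2,4-dien-1-yl 4-methoxybenzyl ether | C/C=C(C)/C=C/COCc1ccc(OC)cc1 | intermediate
6 | (S)-4-benzyloxazolidin-2-one | O=C1N[C@@H](Cc2ccccc2)CO1 | starting material
7 | acryloyl chloride | C=CC(=O)Cl | starting material
8 | (S)-3-acryloyl-4-benzyloxazolidin-2-one | C=CC(=O)N1[C@@H](Cc2ccccc2)COC1=O | intermediate
9 | Diels–Alder adduct, N-acyl oxazolidinone of the all-cis 2-(PMB-oxymethyl)-4,5-dimethylcyclohex-3-ene-1-carboxylic acid | COc1ccc(COC[C@H]2C=C(C)[C@@H](C)C[C@H]2C(=O)N3[C@@H](Cc4ccccc4)COC3=O)cc1 | intermediate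
10 | benzyl ester of the all-cis cyclohexenecarboxylic acid | COc1ccc(COC[C@H]2C=C(C)[C@@H](C)C[C@H]2C(=O)OCc3ccccc3)cc1 | intermediate
11 | benzyl 1-hydroxy ester (C25–OH trans to the C12 side chain) | COc1ccc(COC[C@H]2C=C(C)[C@@H](C)C[C@@]2(O)C(=O)OCc3ccccc3)cc1 | intermediate
12 | epoxy alcohol (C13–C15 epoxide cis to C25–OH) | COc1ccc(COC[C@H]2[C@@H]3O[C@]3(C)[C@@H](C)C[C@@]2(O)C(=O)OCc4ccccc4)cc1 | intermediate
13 | C25 acetate of 12 | COc1ccc(COC[C@H]2[C@@H]3O[C@]3(C)[C@@H](C)C[C@@]2(OC(C)=O)C(=O)OCc4ccccc4)cc1 | intermediate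
14 | spiro tetronic acid (4-hydroxybutenolide spiro at C25, epoxide retained) | COc1ccc(COC[C@H]2[C@@H]3O[C@]3(C)[C@@H](C)C[C@]24OC(=O)C=C4O)cc1 | intermediate
15 | bridged tetronate alcohol (C15–O17–C18 bridge, C13–OH) | COc1ccc(COC[C@H]2[C@H](O)[C@@]3(C)OC4=CC(=O)O[C@@]24C[C@@H]3C)cc1 | intermediate
16 | C13 TBS ether of 15 | COc1ccc(COC[C@H]2[C@H](O[Si](C)(C)C(C)(C)C)[C@@]3(C)OC4=CC(=O)O[C@@]24C[C@@H]3C)cc1 | intermediate
17 | C19-(benzyloxymethyl) tetronate | COc1ccc(COC[C@H]2[C@H](O[Si](C)(C)C(C)(C)C)[C@@]3(C)OC4=C(COCc5ccccc5)C(=O)O[C@@]24C[C@@H]3C)cc1 | intermediate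
18 | primary alcohol (C10–OH) | OC[C@H]1[C@H](O[Si](C)(C)C(C)(C)C)[C@@]2(C)OC3=C(COCc4ccccc4)C(=O)O[C@@]13C[C@@H]2C | intermediate
19 | C10 aldehyde | O=C[C@H]1[C@H](O[Si](C)(C)C(C)(C)C)[C@@]2(C)OC3=C(COCc4ccccc4)C(=O)O[C@@]13C[C@@H]2C | intermediate
20 | ethynylmagnesium bromide | C#C[Mg]Br | starting material
21 | propargylic alcohols, both C10 epimers | C#CC(O)[C@H]1[C@H](O[Si](C)(C)C(C)(C)C)[C@@]2(C)OC3=C(COCc4ccccc4)C(=O)O[C@@]13C[C@@H]2C | intermediate
22 | ynone (C10 ketone) | C#CC(=O)[C@H]1[C@H](O[Si](C)(C)C(C)(C)C)[C@@]2(C)OC3=C(COCc4ccccc4)C(=O)O[C@@]13C[C@@H]2C | intermediate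
23 | (S)-propargylic alcohol at C10 | C#C[C@@H](O)[C@H]1[C@H](O[Si](C)(C)C(C)(C)C)[C@@]2(C)OC3=C(COCc4ccccc4)C(=O)O[C@@]13C[C@@H]2C | intermediate
24 | C10, C13 bis-TBS ether with terminal alkyne | C#C[C@@H](O[Si](C)(C)C(C)(C)C)[C@H]1[C@H](O[Si](C)(C)C(C)(C)C)[C@@]2(C)OC3=C(COCc4ccccc4)C(=O)O[C@@]13C[C@@H]2C | intermediate
25 | (E)-alkenyl pinacol boronate (C9=C7–Bpin) | CC1(C)OB(/C=C/[C@@H](O[Si](C)(C)C(C)(C)C)[C@H]2[C@H](O[Si](C)(C)C(C)(C)C)[C@@]3(C)OC4=C(COCc5ccccc5)C(=O)O[C@@]24C[C@@H]3C)OC1(C)C | intermediate
26 | photocycloadduct, cage-fused cyclobutane (C7–Bpin, both C7 epimers; C19 CH2OBn) | CC1(C)OB(OC1(C)C)C1[C@@H]2[C@@H](O[Si](C)(C)C(C)(C)C)[C@H]3[C@H](O[Si](C)(C)C(C)(C)C)[C@@]4(C)O[C@@]25[C@]1(COCc6ccccc6)C(=O)O[C@@]35C[C@@H]4C | intermediate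
27 | C20 primary alcohol | CC1(C)OB(OC1(C)C)C1[C@@H]2[C@@H](O[Si](C)(C)C(C)(C)C)[C@H]3[C@H](O[Si](C)(C)C(C)(C)C)[C@@]4(C)O[C@@]25[C@]1(CO)C(=O)O[C@@]35C[C@@H]4C | intermediate
28 | C20 aldehyde | CC1(C)OB(OC1(C)C)C1[C@@H]2[C@@H](O[Si](C)(C)C(C)(C)C)[C@H]3[C@H](O[Si](C)(C)C(C)(C)C)[C@@]4(C)O[C@@]25[C@]1(C=O)C(=O)O[C@@]35C[C@@H]4C | intermediate
29 | ethyltriphenylphosphonium bromide | CC[P+](c1ccccc1)(c1ccccc1)c1ccccc1.[Br-] | starting material
30 | C19 (Z)-prop-1-enyl cyclobutyl boronate | CC1(C)OB(OC1(C)C)C1[C@@H]2[C@@H](O[Si](C)(C)C(C)(C)C)[C@H]3[C@H](O[Si](C)(C)C(C)(C)C)[C@@]4(C)O[C@@]25[C@]1(/C=C\C)C(=O)O[C@@]35C[C@@H]4C | intermediate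
31 | cyclobutanol (C7–OH, both epimers) | OC1[C@@H]2[C@@H](O[Si](C)(C)C(C)(C)C)[C@H]3[C@H](O[Si](C)(C)C(C)(C)C)[C@@]4(C)O[C@@]25[C@]1(/C=C\C)C(=O)O[C@@]35C[C@@H]4C | intermediate
32 | cyclobutanone (C7=O) | O=C1[C@@H]2[C@@H](O[Si](C)(C)C(C)(C)C)[C@H]3[C@H](O[Si](C)(C)C(C)(C)C)[C@@]4(C)O[C@@]25[C@]1(/C=C\C)C(=O)O[C@@]35C[C@@H]4C | intermediate
33 | vinylmagnesium bromide | C=C[Mg]Br | starting material
34 | cis-1,2-dialkenylcyclobutanol (vinyl and OH on C7, (Z)-propenyl on C19) | C=C[C@@]1(O)[C@@H]2[C@@H](O[Si](C)(C)C(C)(C)C)[C@H]3[C@H](O[Si](C)(C)C(C)(C)C)[C@@]4(C)O[C@@]25[C@]1(/C=C\C)C(=O)O[C@@]35C[C@@H]4C | intermediate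
35 | potassium enolate of the ring-expanded ketone | C[C@H]1C/C=C([O-])\[C@@H]2[C@@H](O[Si](C)(C)C(C)(C)C)[C@H]3[C@H](O[Si](C)(C)C(C)(C)C)[C@@]4(C)O[C@@]25/C(=C\1)C(=O)O[C@@]35C[C@@H]4C.[K+] | intermediate
36 | eight-membered trimethylsilyl enol ether | C[C@H]1C/C=C(O[Si](C)(C)C)\[C@@H]2[C@@H](O[Si](C)(C)C(C)(C)C)[C@H]3[C@H](O[Si](C)(C)C(C)(C)C)[C@@]4(C)O[C@@]25/C(=C\1)C(=O)O[C@@]35C[C@@H]4C | intermediate
37 | α-hydroxy ketone (C4–OH on the outer face, C7=O) | C[C@H]1C[C@@H](O)C(=O)[C@@H]2[C@@H](O[Si](C)(C)C(C)(C)C)[C@H]3[C@H](O[Si](C)(C)C(C)(C)C)[C@@]4(C)O[C@@]25/C(=C\1)C(=O)O[C@@]35C[C@@H]4C | intermediate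
38 | C20 pinacol boronate (C19, C20 epimers) | C[C@H]1C[C@@H](O)C(=O)[C@@H]2[C@@H](O[Si](C)(C)C(C)(C)C)[C@H]3[C@H](O[Si](C)(C)C(C)(C)C)[C@@]4(C)O[C@@]25C(C1B6OC(C)(C)C(C)(C)O6)C(=O)O[C@@]35C[C@@H]4C | intermediate
39 | diol (C4–OH, C20–OH; C19, C20 epimers) | C[C@H]1C[C@@H](O)C(=O)[C@@H]2[C@@H](O[Si](C)(C)C(C)(C)C)[C@H]3[C@H](O[Si](C)(C)C(C)(C)C)[C@@]4(C)O[C@@]25C(C1O)C(=O)O[C@@]35C[C@@H]4C | intermediate
40 | C4,C7-dione with enolised β-keto lactone | C[C@H]1CC(=O)C(=O)[C@@H]2[C@@H](O[Si](C)(C)C(C)(C)C)[C@H]3[C@H](O[Si](C)(C)C(C)(C)C)[C@@]4(C)O[C@@]25/C(=C\1O)C(=O)O[C@@]35C[C@@H]4C | intermediate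
41 | methylmagnesium bromide | C[Mg]Br | starting material
42 | O11,O14-bis(tert-butyldimethylsilyl) ether of the target | C[C@H]1C[C@](C)(O)C(=O)[C@@H]2[C@@H](O[Si](C)(C)C(C)(C)C)[C@H]3[C@H](O[Si](C)(C)C(C)(C)C)[C@@]4(C)O[C@@]25/C(=C\1O)C(=O)O[C@@]35C[C@@H]4C | intermediate
43 | CNP0115071.1 | C[C@H]1C[C@](C)(O)C(=O)[C@@H]2[C@@H](O)[C@H]3[C@H](O)[C@@]4(C)O[C@@]25/C(=C\1O)C(=O)O[C@@]35C[C@@H]4C | target

**Count and risks**
Total step count: 32. Longest linear sequence: 31 steps (steps 1–3 and 5–32; step 4 is a side branch).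

Step 27 (key step). The alkoxide sits β to the lactone carbonyl, so heterolytic retro-aldol opening of the cyclobutane may outrun the concerted shift and erode the transfer of propenyl geometry to C2 or lead to 1,3-recombination at C19; the inward methyl also crowds O17 in the boat. The fallback is the neutral silyloxy variant. It sets out from 34, which is silylated with N-(trimethylsilyl)imidazole to the C7 trimethylsilyl ether F1. Heating F1 in toluene (sealed tube, 110–140 °C) should then give the thermal [3,3] shift without any alkoxide and deliver the silyl enol ether directly, returning to the route at 36.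

Step 10. After protonation the tertiary epoxide may rearrange by hydride shift or eliminate before the tetronic acid oxygen reaches C15 through the boat conformer. The fallback forms the bridge first with a carboxyl group and builds the butenolide afterwards. It sets out from 12, which is saponified (LiOH, THF/H2O) to the epoxy hydroxy acid F2. CSA then closes the bridged hydroxy δ-lactone F3 by opening the epoxide at C15 with the carboxyl group. The secondary C13–OH is silylated (TBSOTf, 2,6-lutidine, −78 °C) to the silyl ether F4. Heating F4 with Ph3P=C=C=O in toluene acylates the tertiary C25–OH and olefinates the lactone carbonyl by intramolecular Wittig reaction, returning to the route at 16.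

Step 31. The Grignard reagent may enolise the 1,2-dione, attack C7, or show poor facial selectivity. The fallback brings the methyl in as an electrophile. It sets out from 37, which is silylated (TESOTf, 2,6-lutidine) to the α-triethylsilyloxy ketone F5. Deprotonation at C4 with KN(SiMe3)2 and C-methylation with MeI from the outer face should give the α-silyloxy α-methyl ketone F6. Conjugate borylation as in step 29 gives the boronate F7 and perborate oxidation the β-hydroxy lactone F8. Dess–Martin oxidation gives the enolised β-keto lactone F9, and HF·pyridine removes all three silyl groups, returning to the route at 43.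

**Further compounds**
F1 | step 27 | C7 trimethylsilyl ether of 34 | C=C[C@@]1(O[Si](C)(C)C)[C@@H]2[C@@H](O[Si](C)(C)C(C)(C)C)[C@H]3[C@H](O[Si](C)(C)C(C)(C)C)[C@@]4(C)O[C@@]25[C@]1(/C=C\C)C(=O)O[C@@]35C[C@@H]4C
F2 | step 10 | epoxy hydroxy acid from 12 | COc1ccc(COC[C@H]2[C@@H]3O[C@]3(C)[C@@H](C)C[C@@]2(O)C(=O)O)cc1
F3 | step 10 | bridged hydroxy δ-lactone (2-oxabicyclo[2.2.2]octan-3-one with C25–OH and C13–OH) | COc1ccc(COC[C@H]2[C@H](O)[C@@]3(C)OC(=O)[C@]2(O)C[C@@H]3C)cc1
F4 | step 10 | C13 TBS ether of F3 | COc1ccc(COC[C@H]2[C@H](O[Si](C)(C)C(C)(C)C)[C@@]3(C)OC(=O)[C@]2(O)C[C@@H]3C)cc1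
F5 | step 31 | C4 triethylsilyl ether of 37 | C[C@H]1C[C@@H](O[Si](CC)(CC)CC)C(=O)[C@@H]2[C@@H](O[Si](C)(C)C(C)(C)C)[C@H]3[C@H](O[Si](C)(C)C(C)(C)C)[C@@]4(C)O[C@@]25/C(=C\1)C(=O)O[C@@]35C[C@@H]4C
F6 | step 31 | C4-methyl C4-triethylsilyloxy ketone | C[C@H]1C[C@](C)(O[Si](CC)(CC)CC)C(=O)[C@@H]2[C@@H](O[Si](C)(C)C(C)(C)C)[C@H]3[C@H](O[Si](C)(C)C(C)(C)C)[C@@]4(C)O[C@@]25/C(=C\1)C(=O)O[C@@]35C[C@@H]4C
F7 | step 31 | C20 pinacol boronate of F6 | C[C@H]1C[C@](C)(O[Si](CC)(CC)CC)C(=O)[C@@H]2[C@@H](O[Si](C)(C)C(C)(C)C)[C@H]3[C@H](O[Si](C)(C)C(C)(C)C)[C@@]4(C)O[C@@]25C(C1B6OC(C)(C)C(C)(C)O6)C(=O)O[C@@]35C[C@@H]4C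
F8 | step 31 | β-hydroxy lactone (C20–OH) | C[C@H]1C[C@](C)(O[Si](CC)(CC)CC)C(=O)[C@@H]2[C@@H](O[Si](C)(C)C(C)(C)C)[C@H]3[C@H](O[Si](C)(C)C(C)(C)C)[C@@]4(C)O[C@@]25C(C1O)C(=O)O[C@@]35C[C@@H]4C
F9 | step 31 | tris-silyl ether of the target (C4–OTES, O11/O14 TBS) | C[C@H]1C[C@](C)(O[Si](CC)(CC)CC)C(=O)[C@@H]2[C@@H](O[Si](C)(C)C(C)(C)C)[C@H]3[C@H](O[Si](C)(C)C(C)(C)C)[C@@]4(C)O[C@@]25/C(=C\1O)C(=O)O[C@@]35C[C@@H]4C
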